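**Plan**
- Retrosynthesis: after removal of the MOM group on O7, ring B is cut at C1′–C6′ and C2′–C3′, and also at C3′–prenyl and O4′–CH3. This is possible because ring B is a resorcinol monomethyl ether with prenyl on C3′ between O2′ and O4′ and the chroman on C1′, that is, the aromatised form of a 2-prenyl-4-substituted cyclohexane-1,3-dione.
- The dione is traced to a C3-bound malonate (C1′, C2′) and methyl vinyl ketone (C3′–C6′). The malonate comes from a chroman-3-carboxylic acid by one-carbon homologation and carbomethoxylation, and ring C from a salicylaldehyde and acrylonitrile (O1–C2, C3–C4).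
- Forward order: ring A is the starting arene, ring C is closed as a 2H-chromene, and ring B is grown on C3 by Michael–Claisen annulation. It is then prenylated, O-methylated, freed of the auxiliary ester and dehydrogenated to the arene.
- Stereochemistry: the only stereocentre, C3, is set by catalyst-controlled asymmetric hydrogenation of the 2H-chromene-3-carboxylic acid. It is not enolisable after step 7, and its CIP label changes only with the substituents, not with the geometry.

Key step: step 9

Remark: the antipode of the iridium catalyst in step 5 is assumed to be the one that delivers the 3S acid, in line with the parent 2H-chromene-3-carboxylic acids. Primed locants C1′–C6′ denote the carbons of the future ring B throughout.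

**Route**

Step 1
Reactants: 1 5-methoxyresorcinol
Product: 3 2,4-dihydroxy-6-methoxybenzaldehyde, via aryl iminium chloride 2 (not isolated)
Conditions: POCl3, DMF, MeCN, 0 °C → rt; then H2O, 60 °C
Reagents that add atoms: N,N-dimethylformamide CN(C)C=O; water O
Why: Vilsmeier–Haack formylation should go mainly to one of the two equivalent carbons flanked by OH and OMe (para to the other OH), and the minor 2,6-dihydroxy isomer should be removable by crystallisation.

Step 2
Reactants: 3 2,4-dihydroxy-6-methoxybenzaldehyde
Product: 4 2-hydroxy-6-methoxy-4-(methoxymethoxy)benzaldehyde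
Conditions: MOMCl (1.1 equiv), i-Pr2NEt, CH2Cl2, 0 °C
Reagents that add atoms: chloromethyl methyl ether COCCl
Why: Williamson-type O-alkylation should select the free, more acidic 4-OH, because the 2-OH is held in a hydrogen bond to the aldehyde.

Step 3
Reactants: 4 2-hydroxy-6-methoxy-4-(methoxymethoxy)benzaldehyde; 5 acrylonitrile
Product: 6 5-methoxy-7-(methoxymethoxy)-2H-chromene-3-carbonitrile
Conditions: DABCO (0.5 equiv), neat acrylonitrile, reflux
Reagents that add atoms: none
Why: the DABCO-mediated Baylis–Hillman/oxa-Michael annulation of salicylaldehydes with acrylonitrile, followed by loss of water, is a standard entry to 2H-chromene-3-carbonitriles and forms O1–C2 and C3–C4 of ring C.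

Step 4
Reactants: 6 5-methoxy-7-(methoxymethoxy)-2H-chromene-3-carbonitrile
Product: 7 5-methoxy-7-(methoxymethoxy)-2H-chromene-3-carboxylic acid
Conditions: 10% aq. NaOH, reflux; then 1 M HCl, 0 °C, to pH 3
Reagents that add atoms: sodium hydroxide [Na+].[OH-]; water O
Why: alkaline hydrolysis of the conjugated nitrile gives the carboxylate, while the MOM acetal and the chromene are inert to hydroxide and survive a brief cold acidification.

Step 5
Reactants: 7 5-methoxy-7-(methoxymethoxy)-2H-chromene-3-carboxylic acid
Product: 8 (3S)-5-methoxy-7-(methoxymethoxy)chroman-3-carboxylic acid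
Conditions: [Ir(cod)(chiral spiro phosphine–oxazoline)]BArF (1 mol %), H2 (6 atm), Et3N (0.5 equiv), MeOH, rt
Reagents that add atoms: none
Why: carboxylate-directed iridium-catalysed asymmetric hydrogenation is established for 2H-chromene-3-carboxylic acids, and the chiral P,N ligand decides the face of C3=C4 that receives hydrogen and so sets C3 as 3S (the salt with a chiral amine can be crystallised if the enantiomeric purity needs raising).

Step 6
Reactants: 8 (3S)-5-methoxy-7-(methoxymethoxy)chroman-3-carboxylic acid
Product: 10 2-diazo-1-[(3S)-5-methoxy-7-(methoxymethoxy)chroman-3-yl]ethan-1-one, via mixed anhydride 9 (not isolated)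
Conditions: i-BuOCOCl, N-methylmorpholine, THF, −15 °C; then CH2N2, Et2O, 0 °C → rt
Reagents that add atoms: diazomethane C=[N+]=[N-]
Why: this is the first stage of the Arndt–Eistert homologation, in which diazomethane is acylated by a mixed carbonic anhydride formed with a weak base at low temperature so that the α-stereocentre is not epimerised.

Step 7
Reactants: 10 2-diazo-1-[(3S)-5-methoxy-7-(methoxymethoxy)chroman-3-yl]ethan-1-one
Product: 12 methyl 2-[(3R)-5-methoxy-7-(methoxymethoxy)chroman-3-yl]acetate, via ketene 11 (not isolated)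
Conditions: PhCO2Ag (10 mol %), Et3N, MeOH, rt, dark
Reagents that add atoms: methanol CO
Why: in the silver-catalysed Wolff rearrangement C3 migrates with retention and methanol traps the ketene, and the label changes from S to R only because CH2CO2Me ranks below C2.

Step 8
Reactants: 12 methyl 2-[(3R)-5-methoxy-7-(methoxymethoxy)chroman-3-yl]acetate
Product: 13 dimethyl 2-[(3R)-5-methoxy-7-(methoxymethoxy)chroman-3-yl]propanedioate
Conditions: LDA (2.1 equiv), THF, −78 °C; ClCO2Me (1.1 equiv), −78 → 0 °C
Reagents that add atoms: methyl chloroformate COC(=O)Cl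
Why: crossed-Claisen-type C-acylation of the lithium ester enolate gives the malonate, the second equivalent of base takes up the more acidic malonate proton, and C3 is β to the carbonyl and cannot be touched.

Step 9
Reactants: 13 dimethyl 2-[(3R)-5-methoxy-7-(methoxymethoxy)chroman-3-yl]propanedioate; 14 methyl vinyl ketone
Product: 16 methyl 1-[(3R)-5-methoxy-7-(methoxymethoxy)chroman-3-yl]-2,4-dioxocyclohexane-1-carboxylate (both C1 epimers; largely enolised), via Michael adduct 15 (not isolated)
Conditions: NaOMe (0.2 equiv), MeOH, 0 °C → rt; then NaOMe (1.5 equiv), MeOH, 50 °C; AcOH quench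
Reagents that add atoms: none
Why: Catalytic methoxide turns malonate 13 into a soft, stabilised carbanion that adds 1,4 to methyl vinyl ketone and forms C1′–C6′ (15); with stoichiometric methoxide the ketone equilibrates between its two enolates, and the methyl-side enolate acylates on one of the diastereotopic ester carbonyls, expels methoxide and forms C2′–C3′, the sequence being drawn forward by irreversible deprotonation of the new 1,3-dione. The closest known reaction is the classical malonate–enone Michael–Claisen (dimedone-type) synthesis of cyclohexane-1,3-diones, used here with an alkylmalonate and the parent enone. Ring B closes in a 6-(enolendo)-exo-trig acylation, whereas the internal methylene enolate could only reach a four-membered ring and therefore returns to the enolate pool. The one new stereocentre, quaternary C1′, forms without control and does not matter because it is erased when the ring is aromatised, while C3 is never enolisable. The step needs conjugate rather than carbonyl addition and no enone polymerisation, and the second ester secures both by lowering the pKa of the donor so that only catalytic alkoxide is present at 0 °C while the enone is consumed, which a plain acetate enolate would not allow. The extra ester is kept afterwards because the quaternary centre it creates shields O2′ in the later O-methylation.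

Step 10
Reactants: 16 methyl 1-[(3R)-5-methoxy-7-(methoxymethoxy)chroman-3-yl]-2,4-dioxocyclohexane-1-carboxylate; 17 prenyl acetate
Product: 18 methyl 1-[(3R)-5-methoxy-7-(methoxymethoxy)chroman-3-yl]-3-(3-methylbut-2-en-1-yl)-2,4-dioxocyclohexane-1-carboxylate
Conditions: Pd(PPh3)4 (3 mol %), DBU (1.1 equiv), THF, 40 °C
Reagents that add atoms: none
Why: in this Tsuji–Trost allylation the soft dione enolate should attack the unsubstituted terminus of the π-(1,1-dimethylallyl)palladium complex and place a linear prenyl group on C3′ between the carbonyls, while any O-allylated material re-ionises and is funnelled to the C-alkylated product.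

Step 11
Reactants: 18 methyl 1-[(3R)-5-methoxy-7-(methoxymethoxy)chroman-3-yl]-3-(3-methylbut-2-en-1-yl)-2,4-dioxocyclohexane-1-carboxylate
Product: 19 methyl 1-[(3R)-5-methoxy-7-(methoxymethoxy)chroman-3-yl]-4-methoxy-3-(3-methylbut-2-en-1-yl)-2-oxocyclohex-3-ene-1-carboxylate
Conditions: Me2SO4 (1.2 equiv), K2CO3, acetone, reflux
Reagents that add atoms: dimethyl sulfate COS(=O)(=O)OC
Why: O-alkylation of the 2-alkyl-1,3-dione enolate with a hard methylating agent should occur on O4′, because O2′ is screened by the adjacent quaternary C1′ that carries the ester and the chroman.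

Step 12
Reactants: 19 methyl 1-[(3R)-5-methoxy-7-(methoxymethoxy)chroman-3-yl]-4-methoxy-3-(3-methylbut-2-en-1-yl)-2-oxocyclohex-3-ene-1-carboxylate
Product: 20 6-[(3R)-5-methoxy-7-(methoxymethoxy)chroman-3-yl]-3-methoxy-2-(3-methylbut-2-en-1-yl)cyclohex-2-en-1-one (C6 epimers)
Conditions: LiCl (3 equiv), H2O (2 equiv), DMSO, 140 °C
Reagents that add atoms: none
Why: in this Krapcho dealkoxycarbonylation chloride attacks the ester methyl group, the β-keto carboxylate loses CO2 and the enolate is protonated at C1′, whereas the enol ether methyl group has no decarboxylation to drive its cleavage and should remain.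

Step 13
Reactants: 20 6-[(3R)-5-methoxy-7-(methoxymethoxy)chroman-3-yl]-3-methoxy-2-(3-methylbut-2-en-1-yl)cyclohex-2-en-1-one
Product: 24 6-[(3R)-5-methoxy-7-(methoxymethoxy)chroman-3-yl]-3-methoxy-2-(3-methylbut-2-en-1-yl)phenol, via α′-selenide 21 (not isolated), via selenoxide 22 (not isolated), via cross-conjugated dienone 23 (not isolated)
Conditions: LDA (1.2 equiv), THF, −78 °C; PhSeBr (1.1 equiv), −78 °C; then 30% H2O2 (2.5 equiv), pyridine, CH2Cl2, 0 °C → rt
Reagents that add atoms: none
Why: in this Reich–Sharpless selenoxide dehydrogenation the kinetic α′-enolate of the vinylogous ester is selenenylated at C1′, and after oxidation the syn-elimination should take a hydrogen of the ring methylene C6′ rather than the exocyclic methine on C3, giving a dienone that enolises at once to the phenol.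

Step 14
Reactants: 24 6-[(3R)-5-methoxy-7-(methoxymethoxy)chroman-3-yl]-3-methoxy-2-(3-methylbut-2-en-1-yl)phenol
Product: 25 (3R)-3-[2-hydroxy-4-methoxy-3-(3-methylbut-2-en-1-yl)phenyl]-5-methoxychroman-7-ol
Conditions: 1 M HCl in MeOH, 0 °C → rt, stopped at full conversion
Reagents that add atoms: none
Why: acid-catalysed methanolysis of the aryl MOM acetal should proceed under conditions too mild for addition of the 2′-OH to the neighbouring prenyl alkene.

**Compound list**

1 | 5-methoxyresorcinol | COc1cc(O)cc(O)c1 | starting material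
2 | N-[(2,4-dihydroxy-6-methoxyphenyl)methylidene]-N-methylmethanaminium chloride | COc1cc(O)cc(O)c1C=[N+](C)C.[Cl-] | intermediate
3 | 2,4-dihydroxy-6-methoxybenzaldehyde | COc1cc(O)cc(O)c1C=O | intermediate
4 | 2-hydroxy-6-methoxy-4-(methoxymethoxy)benzaldehyde | COCOc1cc(O)c(C=O)c(OC)c1 | intermediate
5 | acrylonitrile | C=CC#N | starting material
6 | 5-methoxy-7-(methoxymethoxy)-2H-chromene-3-carbonitrile | COc1cc(OCOC)cc2c1C=C(C#N)CO2 | intermediate
7 | 5-methoxy-7-(methoxymethoxy)-2H-chromene-3-carboxylic acid | COc1cc(OCOC)cc2c1C=C(C(=O)O)CO2 | intermediate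
8 | (3S)-5-methoxy-7-(methoxymethoxy)chroman-3-carboxylic acid | COc1cc(OCOC)cc2c1C[C@H](C(=O)O)CO2 | intermediate
9 | (3S)-5-methoxy-7-(methoxymethoxy)chroman-3-carboxylic isobutyl carbonic anhydride | COc1cc(OCOC)cc2c1C[C@H](C(=O)OC(=O)OCC(C)C)CO2 | intermediate
10 | 2-diazo-1-[(3S)-5-methoxy-7-(methoxymethoxy)chroman-3-yl]ethan-1-one | COc1cc(OCOC)cc2c1C[C@H](C(=O)C=[N+]=[N-])CO2 | intermediate
11 | 2-[(3R)-5-methoxy-7-(methoxymethoxy)chroman-3-yl]ethen-1-one (ketene) | COc1cc(OCOC)cc2c1C[C@H](C=C=O)CO2 | intermediate
12 | methyl 2-[(3R)-5-methoxy-7-(methoxymethoxy)chroman-3-yl]acetate | COc1cc(OCOC)cc2c1C[C@H](CC(=O)OC)CO2 | intermediate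
13 | dimethyl 2-[(3R)-5-methoxy-7-(methoxymethoxy)chroman-3-yl]propanedioate | COc1cc(OCOC)cc2c1C[C@H](C(C(=O)OC)C(=O)OC)CO2 | intermediate
14 | methyl vinyl ketone | CC(=O)C=C | starting material
15 | dimethyl 2-[(3R)-5-methoxy-7-(methoxymethoxy)chroman-3-yl]-2-(3-oxobutyl)propanedioate | COc1cc(OCOC)cc2c1C[C@H](C(CCC(C)=O)(C(=O)OC)C(=O)OC)CO2 | intermediate
16 | methyl 1-[(3R)-5-methoxy-7-(methoxymethoxy)chroman-3-yl]-2,4-dioxocyclohexane-1-carboxylate (C1 epimers) | COc1cc(OCOC)cc2c1C[C@H](C1(C(=O)OC)CCC(=O)CC1=O)CO2 | intermediate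
17 | prenyl acetate (3-methylbut-2-en-1-yl acetate) | CC(C)=CCOC(C)=O | starting material
18 | methyl 1-[(3R)-5-methoxy-7-(methoxymethoxy)chroman-3-yl]-3-(3-methylbut-2-en-1-yl)-2,4-dioxocyclohexane-1-carboxylate | COc1cc(OCOC)cc2c1C[C@H](C1(C(=O)OC)CCC(=O)C(CC=C(C)C)C1=O)CO2 | intermediate
19 | methyl 1-[(3R)-5-methoxy-7-(methoxymethoxy)chroman-3-yl]-4-methoxy-3-(3-methylbut-2-en-1-yl)-2-oxocyclohex-3-ene-1-carboxylate | COc1cc(OCOC)cc2c1C[C@H](C1(C(=O)OC)CCC(OC)=C(CC=C(C)C)C1=O)CO2 | intermediate
20 | 6-[(3R)-5-methoxy-7-(methoxymethoxy)chroman-3-yl]-3-methoxy-2-(3-methylbut-2-en-1-yl)cyclohex-2-en-1-one | COc1cc(OCOC)cc2c1C[C@H](C1CCC(OC)=C(CC=C(C)C)C1=O)CO2 | intermediate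
21 | 6-[(3S)-5-methoxy-7-(methoxymethoxy)chroman-3-yl]-3-methoxy-2-(3-methylbut-2-en-1-yl)-6-(phenylselanyl)cyclohex-2-en-1-one (same geometry at C3; label changed by the selenium priority) | COc1cc(OCOC)cc2c1C[C@H](C1([Se]c3ccccc3)CCC(OC)=C(CC=C(C)C)C1=O)CO2 | intermediate
22 | 6-(benzeneseleninyl)-6-[(3S)-5-methoxy-7-(methoxymethoxy)chroman-3-yl]-3-methoxy-2-(3-methylbut-2-en-1-yl)cyclohex-2-en-1-one | COc1cc(OCOC)cc2c1C[C@H](C1([Se](=O)c3ccccc3)CCC(OC)=C(CC=C(C)C)C1=O)CO2 | intermediate
23 | 6-[(3R)-5-methoxy-7-(methoxymethoxy)chroman-3-yl]-3-methoxy-2-(3-methylbut-2-en-1-yl)cyclohexa-2,5-dien-1-one | COc1cc(OCOC)cc2c1C[C@H](C1=CCC(OC)=C(CC=C(C)C)C1=O)CO2 | intermediate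
24 | 6-[(3R)-5-methoxy-7-(methoxymethoxy)chroman-3-yl]-3-methoxy-2-(3-methylbut-2-en-1-yl)phenol | COc1cc(OCOC)cc2c1C[C@H](c1ccc(OC)c(CC=C(C)C)c1O)CO2 | intermediate
25 | (3R)-3-[2-hydroxy-4-methoxy-3-(3-methylbut-2-en-1-yl)phenyl]-5-methoxychroman-7-ol | COc1cc(O)cc2c1C[C@H](c1ccc(OC)c(CC=C(C)C)c1O)CO2 | target

**Summary**

Total step count: 14. Longest linear sequence: 14 steps (1 → 25).

Steps most likely to fail:

Step 13. Deprotonation at the crowded tertiary α′-carbon C1′ may be slow or may compete with γ-deprotonation, selenenylation of the fully substituted enolate carbon may stall, and any syn-elimination toward the exocyclic methine hydrogen would erase the C3 configuration. The fallback sets out from 19 and comes back at 24, and exchanges the order of dehydrogenation and ester removal. In 19 the α′-position is still quaternary, so LDA in THF/DMPU can only remove a γ-hydrogen at C5′. The extended enolate of the β-alkoxy enone is selenenylated at that carbon with PhSeBr to give methyl 1-[(3R)-5-methoxy-7-(methoxymethoxy)chroman-3-yl]-4-methoxy-3-(3-methylbut-2-en-1-yl)-2-oxo-5-(phenylselanyl)cyclohex-3-ene-1-carboxylate F1. Oxidation with H2O2/pyridine gives the corresponding 5-(benzeneseleninyl) compound F2, which can eliminate only into the ring methylene C6′ and should give methyl 1-[(3R)-5-methoxy-7-(methoxymethoxy)chroman-3-yl]-4-methoxy-3-(3-methylbut-2-en-1-yl)-2-oxocyclohexa-3,5-diene-1-carboxylate F3. Treatment of this blocked dienone with LiCl in DMF at 80 °C removes the ester, and the ring aromatises directly to 24; step 12 is bypassed.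

Step 9. Reversion of the conjugate addition or base-induced oligomerisation of the enone may outrun addition of the hindered tertiary malonate anion, or methoxide may cleave an ester before the ring closes. The fallback sets out from 13 and comes back at 16, and makes C1′–C6′ by alkylation instead of conjugate addition. Malonate 13 is deprotonated with NaH in DMF and alkylated with 2-(2-bromoethyl)-2-methyl-1,3-dioxolane (cat. NaI, 60 °C) to give dimethyl 2-[(3R)-5-methoxy-7-(methoxymethoxy)chroman-3-yl]-2-[2-(2-methyl-1,3-dioxolan-2-yl)ethyl]propanedioate F4. The ketal is opened with PPTS in wet acetone at 45 °C to give 15, this time isolated, which is closed to 16 with t-BuOK in THF at 0 °C.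

Step 12. Chloride may also attack the methyl group of the enol ether, or the substrate may degrade at the temperature needed to cleave the hindered ester. The fallback sets out from 18 and comes back at 20, and removes the ester before the enol ether exists. Compound 18 is heated with LiCl in wet DMSO at 130 °C to give 4-[(3R)-5-methoxy-7-(methoxymethoxy)chroman-3-yl]-2-(3-methylbut-2-en-1-yl)cyclohexane-1,3-dione F5, which is O-methylated with Me2SO4/K2CO3 in acetone to 20. The regiochemistry then rests only on the hindrance of the tertiary C1′ substituent, so isomeric purity has to be secured by chromatography.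

**Further compounds**

F1 | step 13 | methyl 1-[(3R)-5-methoxy-7-(methoxymethoxy)chroman-3-yl]-4-methoxy-3-(3-methylbut-2-en-1-yl)-2-oxo-5-(phenylselanyl)cyclohex-3-ene-1-carboxylate | COc1cc(OCOC)cc2c1C[C@H](C1(C(=O)OC)CC([Se]c3ccccc3)C(OC)=C(CC=C(C)C)C1=O)CO2
F2 | step 13 | methyl 5-(benzeneseleninyl)-1-[(3R)-5-methoxy-7-(methoxymethoxy)chroman-3-yl]-4-methoxy-3-(3-methylbut-2-en-1-yl)-2-oxocyclohex-3-ene-1-carboxylate | COc1cc(OCOC)cc2c1C[C@H](C1(C(=O)OC)CC([Se](=O)c3ccccc3)C(OC)=C(CC=C(C)C)C1=O)CO2
F3 | step 13 | methyl 1-[(3R)-5-methoxy-7-(methoxymethoxy)chroman-3-yl]-4-methoxy-3-(3-methylbut-2-en-1-yl)-2-oxocyclohexa-3,5-diene-1-carboxylate | COc1cc(OCOC)cc2c1C[C@H](C1(C(=O)OC)C=CC(OC)=C(CC=C(C)C)C1=O)CO2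
F4 | step 9 | dimethyl 2-[(3R)-5-methoxy-7-(methoxymethoxy)chroman-3-yl]-2-[2-(2-methyl-1,3-dioxolan-2-yl)ethyl]propanedioate | COc1cc(OCOC)cc2c1C[C@H](C(CCC1(C)OCCO1)(C(=O)OC)C(=O)OC)CO2
F5 | step 12 | 4-[(3R)-5-methoxy-7-(methoxymethoxy)chroman-3-yl]-2-(3-methylbut-2-en-1-yl)cyclohexane-1,3-dione | COc1cc(OCOC)cc2c1C[C@H](C1CCC(=O)C(CC=C(C)C)C1=O)CO2
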